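The constants give the free base a hold on acid 122 times that of the nucleophile, so I let the base take up acid first.

electrophile 0.10 M; protonated nucleophile 0.150 M; time 6.0 h

    acid set free + free base ⇌ salt of the base, settled at all times (K1 = 2.2 × 10⁵ M⁻¹)
    nucleophile + acid set free ⇌ protonated nucleophile, settled at all times (K2 = 1800 M⁻¹)
    electrophile + nucleophile → acid set free + target (k3 = 39 M⁻¹ h⁻¹)
    2 electrophile → self-condensation product (k4 = 0.16 M⁻¹ h⁻¹)

- the concentration of free base at which the part of the electrophile that has reacted at 6.0 h is just 80 %, in M

- in percentages every species weighs as the electrophile in it: one self-condensation product counts as two
- a doubled species enters its step squared and goes two at a time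
- the amount of free base is what is sought; it is there from the start
- run time (flask): 6.0 h

- The base frees the nucleophile from its protonated form at once. With the electrophile as charged, the nucleophile's half-life by the main step was 0.178 h, far below the run time. The first half-life by self-condensation was 31.2 h, far above it, so I dropped that step.
- Each turn consumes one nucleophile and frees one acid, and I let that acid take up a second nucleophile, so I counted two nucleophile per turn. So c(nucleophile) falls as the base charged minus twice the turnover, and the knee comes at a turnover of half the base charged. Reaching 80 % without a knee took 0.160 M of base.
- Past the knee, I took the protonated nucleophile as the nucleophile's resting state, and any shortfall of base below that figure as the free acid at the end.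
- Integrating the slow rate, with c(electrophile) times c(protonated nucleophile) replaced by its mean, makes the shortfall squared over four times that mean equal the tail budget, the main rate constant times the run time over K2: 0.130.
- End values, 0.0200 M of electrophile and 0.0700 M of protonated nucleophile, gave a shortfall of 0.0270 M, with c(electrophile) at the knee 0.0335 M. Its mean with the end value, 0.0267 M, gave a shortfall of 0.0327 M, so I committed to 0.127 M of free base.
- The forecast said 0.133 M, between 0.124 M and 0.142 M, above mine, on the ground that “The reaction runs fast until the base is used up and then crawls as free acid locks up the nucleophile”.
- The simulation gave 0.131 M, and in that flask 0.0249 % of the charged free base was still free at 3.00 h, with 74.9 % of the electrophile used. My tail sum on that charge came to 0.0988, against the budget of 0.130. A flask with 0.105 M of free base reached 72.1 % at 6.0 h, and the same sum on it came to 0.117.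

(The constants used here are invented; the flask was simulated.)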